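**Retrosynthetic overview**

- Numbering: ring A = C1 (OMe), C2 (H), C3 (CH3), C4 (Cl), C5 (OH), C6 (bridging C=O); ring B = C1′ (C=O), C2′ (CHO), C3′ (OH), C4′ (H), C5′ (OH), C6′ (prenyl). The plan rests on ring A, a fully substituted resorcinol monomethyl ether with the bridging carbon on C6 between C5–OH and C1–OMe, Cl on C4 and CH3 on C3. This is the substitution pattern that a cyclobutenone/alkoxyalkyne benzannulation produces.
- End game: the diaryl ketone comes from a silyl-protected benzhydrol (phenol capping, desilylation, oxidation). The three MOM ethers and the dioxane-masked C2′ aldehyde are hydrolysed last.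
- Key disconnection: ring A is built de novo from racemic 4-chloro-3-methylcyclobutenone and a 1-methoxyalkyne carrying ring B. The ketene/ynol ether [2+2] makes C5–C6 and C1–C2, and a 6π electrocyclisation closes the ring at C4–C5.
- The alkyne comes from lithium methoxyacetylide and the ring-B aldehyde. That aldehyde is made from methyl 3,5-dihydroxybenzoate by 2′,6′-dibromination and two successive Br/Li exchanges (prenyl at C6′, formyl at C2′). The cyclobutenone comes from dichloroketene plus propyne and removal of one chlorine.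
- Ring order: ring B is present in the starting benzoate; ring A is the only ring formed, in step 14.

Key step: step 14

Remark: the target has no stereocentre or other stereogenic element, so it is a single achiral compound; the carbinol and C–Cl centres of intermediates are carried as racemates (left unspecified in the SMILES) and are erased by the benzannulation and the benzhydrol oxidation.

**Route**

Step 1
Reactants: 1 methyl 3,5-dihydroxybenzoate
Product: 2 methyl 3,5-bis(methoxymethoxy)benzoate
Conditions: MOMCl, i-Pr2NEt, CH2Cl2, 0 °C → rt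
Reagents that add atoms: chloromethyl methyl ether (MOMCl), COCCl
Why: O-alkylation of both phenols with MOMCl under amine base (MOM ether formation) should proceed cleanly and leaves the ester untouched.

Step 2
Reactants: 2 methyl 3,5-bis(methoxymethoxy)benzoate
Product: 3 [3,5-bis(methoxymethoxy)phenyl]methanol
Conditions: LiAlH4, THF, 0 °C
Reagents that add atoms: none
Why: Hydride reduction of the benzoate ester to the benzylic alcohol; MOM acetals are inert to LiAlH4.

Step 3
Reactants: 3 [3,5-bis(methoxymethoxy)phenyl]methanol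
Product: 4 [2,6-dibromo-3,5-bis(methoxymethoxy)phenyl]methanol
Conditions: NBS (2.1 equiv), MeCN, 0 °C → rt
Reagents that add atoms: N-bromosuccinimide, O=C1CCC(=O)N1Br
Why: Electrophilic aromatic bromination of a resorcinol diether goes to the two equivalent positions that are ortho to one OMOM and para to the other (flanking the CH2OH) in preference to the doubly ortho C4′ site, and NBS generates no strong acid that would cleave the MOM ethers.

Step 4
Reactants: 4 [2,6-dibromo-3,5-bis(methoxymethoxy)phenyl]methanol
Product: 5 {[2,6-dibromo-3,5-bis(methoxymethoxy)phenyl]methoxy}tri(propan-2-yl)silane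
Conditions: TIPSCl, imidazole, DMF, rt
Reagents that add atoms: chlorotri(propan-2-yl)silane (TIPSCl), CC(C)[Si](Cl)(C(C)C)C(C)C
Why: Silylation of the primary alcohol; the bulky TIPS group is chosen so that the ortho-lithiated arenes of the next two steps do not undergo 1,4 O→C silyl migration (retro-Brook rearrangement).

Step 5
Reactants: 5 {[2,6-dibromo-3,5-bis(methoxymethoxy)phenyl]methoxy}tri(propan-2-yl)silane; 6 1-bromo-3-methylbut-2-ene (prenyl bromide)
Product: 8 {[2-bromo-3,5-bis(methoxymethoxy)-6-(3-methylbut-2-en-1-yl)phenyl]methoxy}tri(propan-2-yl)silane, via monolithiated arene 7 (not isolated)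
Conditions: n-BuLi (1.05 equiv), THF, −78 °C; CuBr·SMe2 (10 mol%), prenyl bromide, −78 → 0 °C
Reagents that add atoms: none
Why: Bromine–lithium exchange on one of the two equivalent bromides (a second exchange on the monoanion is disfavoured) followed by copper-catalysed allylic substitution, in which the hindered aryl metal attacks the unsubstituted α-carbon of prenyl bromide (SN2) to give the linear prenyl arene.

Step 6
Reactants: 8 {[2-bromo-3,5-bis(methoxymethoxy)-6-(3-methylbut-2-en-1-yl)phenyl]methoxy}tri(propan-2-yl)silane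
Product: 10 2,4-bis(methoxymethoxy)-5-(3-methylbut-2-en-1-yl)-6-{[tri(propan-2-yl)silyl]oxymethyl}benzaldehyde, via aryllithium 9 (not isolated)
Conditions: n-BuLi, THF, −78 °C; DMF, −78 → 0 °C; H2O
Reagents that add atoms: N,N-dimethylformamide, CN(C)C=O
Why: A second bromine–lithium exchange, faster at −78 °C than any deprotonation of the prenyl CH2, and Bouveault formylation of the OMOM-chelated aryllithium with DMF install the C2′ formyl group.

Step 7
Reactants: 10 2,4-bis(methoxymethoxy)-5-(3-methylbut-2-en-1-yl)-6-{[tri(propan-2-yl)silyl]oxymethyl}benzaldehyde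
Product: 11 {[2-(1,3-dioxan-2-yl)-3,5-bis(methoxymethoxy)-6-(3-methylbut-2-en-1-yl)phenyl]methoxy}tri(propan-2-yl)silane
Conditions: TMSO(CH2)3OTMS, TMSOTf (5 mol%), CH2Cl2, −78 → −30 °C; pyridine quench
Reagents that add atoms: 1,3-bis(trimethylsilyloxy)propane, C[Si](C)(C)OCCCO[Si](C)(C)C
Why: Noyori acetalisation (silyl-transfer acetal formation with catalytic TMSOTf at low temperature) masks the aldehyde as the 1,3-dioxane without protic acid, so the aryl MOM ethers, the TIPS ether and the prenyl group should survive.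

Step 8
Reactants: 11 {[2-(1,3-dioxan-2-yl)-3,5-bis(methoxymethoxy)-6-(3-methylbut-2-en-1-yl)phenyl]methoxy}tri(propan-2-yl)silane
Product: 12 [2-(1,3-dioxan-2-yl)-3,5-bis(methoxymethoxy)-6-(3-methylbut-2-en-1-yl)phenyl]methanol
Conditions: TBAF, THF, 0 °C → rt
Reagents that add atoms: none
Why: Fluoride cleavage of the silyl ether frees the C1′ hydroxymethyl group; acetals and MOM ethers are stable to TBAF.

Step 9
Reactants: 12 [2-(1,3-dioxan-2-yl)-3,5-bis(methoxymethoxy)-6-(3-methylbut-2-en-1-yl)phenyl]methanol
Product: 13 2-(1,3-dioxan-2-yl)-3,5-bis(methoxymethoxy)-6-(3-methylbut-2-en-1-yl)benzaldehyde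
Conditions: Dess–Martin periodinane, pyridine, CH2Cl2, 0 °C → rt
Reagents that add atoms: none
Why: Dess–Martin oxidation of the hindered benzylic alcohol to the aldehyde, with pyridine buffering the acetic acid so that the dioxane and MOM groups are kept.

Step 10
Reactants: 13 2-(1,3-dioxan-2-yl)-3,5-bis(methoxymethoxy)-6-(3-methylbut-2-en-1-yl)benzaldehyde; 14 2-chloro-1,1-dimethoxyethane (chloroacetaldehyde dimethyl acetal)
Product: 16 rac-1-[2-(1,3-dioxan-2-yl)-3,5-bis(methoxymethoxy)-6-(3-methylbut-2-en-1-yl)phenyl]-3-methoxyprop-2-yn-1-ol, via lithium methoxyethynide 15 (not isolated)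
Conditions: Et2NH, n-BuLi (→ LiNEt2, 3.2 equiv per chloroacetal), THF, 0 °C; chloroacetal (2 equiv); then the aldehyde, −78 → −40 °C; pH 7 buffer
Reagents that add atoms: none
Why: Double elimination (MeOH, then HCl) from the chloroacetal with lithium diethylamide gives lithium methoxyacetylide in situ, a small nucleophile that adds 1,2 to the non-enolisable hindered aldehyde (Arens-type alkoxyethynylation); the new carbinol centre forms as the racemate and is oxidised away later.

Step 11
Reactants: 16 rac-1-[2-(1,3-dioxan-2-yl)-3,5-bis(methoxymethoxy)-6-(3-methylbut-2-en-1-yl)phenyl]-3-methoxyprop-2-yn-1-ol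
Product: 17 rac-tert-butyl({1-[2-(1,3-dioxan-2-yl)-3,5-bis(methoxymethoxy)-6-(3-methylbut-2-en-1-yl)phenyl]-3-methoxyprop-2-yn-1-yl}oxy)dimethylsilane
Conditions: TBSCl, imidazole, DMAP (cat.), DMF, rt; chromatography on Et3N-deactivated silica
Reagents that add atoms: tert-butylchlorodimethylsilane (TBSCl), CC(C)(C)[Si](C)(C)Cl
Why: Silylation of the crude propargylic alcohol under basic conditions caps the hydroxyl, which would otherwise add to ketenes, and avoids the acid-induced Meyer–Schuster rearrangement to which γ-hydroxy ynol ethers are prone.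

Step 12
Reactants: 18 trichloroacetyl chloride; 19 propyne
Product: 21 4,4-dichloro-3-methylcyclobut-2-en-1-one, via dichloroketene 20 (not isolated)
Conditions: Zn–Cu couple, Et2O–DME, propyne (excess, dry-ice condenser), 0 °C → rt
Reagents that add atoms: none
Why: Zinc dehalogenation of the acid chloride generates dichloroketene, whose [2+2] cycloaddition with the terminal alkyne joins the ketene carbonyl carbon to the alkyne CH, placing the methyl group at C3 next to the CCl2 carbon.

Step 13
Reactants: 21 4,4-dichloro-3-methylcyclobut-2-en-1-one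
Product: 22 rac-4-chloro-3-methylcyclobut-2-en-1-one
Conditions: Zn dust (1.1 equiv), AcOH, TMEDA, EtOH, −10 → 0 °C
Reagents that add atoms: none
Why: Zinc/acetic acid reductive dechlorination of an α,α-dichloro ketone removes the first chlorine of the gem-dichloride faster than the second, so limiting zinc at low temperature should stop at the racemic monochloride, while TMEDA ties up ZnCl2 that would otherwise promote chloride migration to C2.

Step 14
Reactants: 17 rac-tert-butyl({1-[2-(1,3-dioxan-2-yl)-3,5-bis(methoxymethoxy)-6-(3-methylbut-2-en-1-yl)phenyl]-3-methoxyprop-2-yn-1-yl}oxy)dimethylsilane; 22 rac-4-chloro-3-methylcyclobut-2-en-1-one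
Product: 27 rac-2-{[tert-butyl(dimethyl)silyl]oxy[2-(1,3-dioxan-2-yl)-3,5-bis(methoxymethoxy)-6-(3-methylbut-2-en-1-yl)phenyl]methyl}-6-chloro-3-methoxy-5-methylphenol, via chlorovinylketene 23 (not isolated), via vinylcyclobutenone 24 (not isolated), via dienylketene 25 (not isolated), via cyclohexadienone 26 (not isolated)
Conditions: cyclobutenone (2 equiv, in two portions), toluene (0.5 M), 80 °C then 110 °C, sealed tube, N2
Reagents that add atoms: none
Why: Proposed new method: thermal 4π ring opening of the cyclobutenone (chlorine rotating outward) should give the (E)-chlorovinylketene, which undergoes [2+2] cycloaddition with the electron-rich alkyne to a 4-vinylcyclobutenone; a second, reversible 4π opening gives the dienylketene, 6π electrocyclisation gives the 6-chlorocyclohexa-2,4-dienone, and enolisation delivers the phenol. The closest known reaction type is the Danheiser benzannulation of cyclobutenones with alkoxyalkynes, which has not been run with a 4-halocyclobutenone, although thermal opening of 4-chlorocyclobutenones to chlorovinylketenes is itself established. Ring A is closed by the 6π electrocyclisation (C4–C5 bond) after the [2+2] has made C5–C6 and C1–C2. No stereocentre is created: the sp3 C–Cl carbon of the dienone disappears on tautomerisation and the carbinol centre is carried through as the racemate. The step needs regioselectivity in the [2+2], which the polarity of the ynol ether secures (its β-carbon, bearing the ring-B carbinol, bonds to the ketene carbonyl carbon, so that substituent ends up between OH and OMe), and a chlorine that lies outside the 6π transition state, which the outward torquoselectivity of a C4 donor substituent secures. A methoxyalkyne has no β-hydrogen and so cannot undergo the retro-ene fragmentation that limits ethoxyalkynes on heating, and the two ring-A oxygens arrive already differentiated (OMe from the alkyne, free OH from the ketene).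

Step 15
Reactants: 27 rac-2-{[tert-butyl(dimethyl)silyl]oxy[2-(1,3-dioxan-2-yl)-3,5-bis(methoxymethoxy)-6-(3-methylbut-2-en-1-yl)phenyl]methyl}-6-chloro-3-methoxy-5-methylphenol
Product: 28 rac-tert-butyl{[3-chloro-6-methoxy-2-(methoxymethoxy)-4-methylphenyl][2-(1,3-dioxan-2-yl)-3,5-bis(methoxymethoxy)-6-(3-methylbut-2-en-1-yl)phenyl]methoxy}dimethylsilane
Conditions: MOMCl, i-Pr2NEt, CH2Cl2, 0 → 40 °C
Reagents that add atoms: chloromethyl methyl ether (MOMCl), COCCl
Why: MOM ether formation on the only free hydroxyl caps the C5 phenol, so that the ortho-hydroxybenzhydrol (prone to ortho-quinone methide formation and phenol oxidation) is never exposed in the next two steps, and the group leaves with the others in the final hydrolysis.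

Step 16
Reactants: 28 rac-tert-butyl{[3-chloro-6-methoxy-2-(methoxymethoxy)-4-methylphenyl][2-(1,3-dioxan-2-yl)-3,5-bis(methoxymethoxy)-6-(3-methylbut-2-en-1-yl)phenyl]methoxy}dimethylsilane
Product: 29 rac-[3-chloro-6-methoxy-2-(methoxymethoxy)-4-methylphenyl][2-(1,3-dioxan-2-yl)-3,5-bis(methoxymethoxy)-6-(3-methylbut-2-en-1-yl)phenyl]methanol
Conditions: TBAF, THF, 0 °C → rt (warm to 40 °C if slow)
Reagents that add atoms: none
Why: Fluoride desilylation of the benzhydryl TBS ether; the small fluoride nucleophile reaches silicon despite the flanking ortho substituents, and MOM ethers and the dioxane are unaffected.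

Step 17
Reactants: 29 rac-[3-chloro-6-methoxy-2-(methoxymethoxy)-4-methylphenyl][2-(1,3-dioxan-2-yl)-3,5-bis(methoxymethoxy)-6-(3-methylbut-2-en-1-yl)phenyl]methanol
Product: 30 [3-chloro-6-methoxy-2-(methoxymethoxy)-4-methylphenyl][2-(1,3-dioxan-2-yl)-3,5-bis(methoxymethoxy)-6-(3-methylbut-2-en-1-yl)phenyl]methanone
Conditions: Dess–Martin periodinane, pyridine, CH2Cl2, rt
Reagents that add atoms: none
Why: Dess–Martin oxidation of the tetra-ortho-substituted diaryl carbinol to the benzophenone, a reagent that tolerates such hindrance and, buffered, the acetal groups; it removes the only stereocentre.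

Step 18
Reactants: 30 [3-chloro-6-methoxy-2-(methoxymethoxy)-4-methylphenyl][2-(1,3-dioxan-2-yl)-3,5-bis(methoxymethoxy)-6-(3-methylbut-2-en-1-yl)phenyl]methanone
Product: 31 Pestalone F, 2-(3-chloro-2-hydroxy-6-methoxy-4-methylbenzoyl)-4,6-dihydroxy-3-(3-methylbut-2-en-1-yl)benzaldehyde
Conditions: 2 M aq. HCl, THF, rt → 40 °C
Reagents that add atoms: water, O
Why: Acid-catalysed hydrolysis of the three aryl MOM acetals and of the electron-rich aryl 1,3-dioxane (the aldehyde oxygen coming from water) under dilute acid, conditions of the kind commonly used to remove MOM groups from prenylated phenols without cyclising the prenyl chain.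

**Compound list**

1 | methyl 3,5-dihydroxybenzoate | COC(=O)c1cc(O)cc(O)c1 | starting material
2 | methyl 3,5-bis(methoxymethoxy)benzoate | COCOc1cc(OCOC)cc(c1)C(=O)OC | intermediate
3 | [3,5-bis(methoxymethoxy)phenyl]methanol | COCOc1cc(CO)cc(OCOC)c1 | intermediate
4 | [2,6-dibromo-3,5-bis(methoxymethoxy)phenyl]methanol | COCOc1cc(OCOC)c(Br)c(CO)c1Br | intermediate
5 | {[2,6-dibromo-3,5-bis(methoxymethoxy)phenyl]methoxy}tri(propan-2-yl)silane | COCOc1cc(OCOC)c(Br)c(CO[Si](C(C)C)(C(C)C)C(C)C)c1Br | intermediate
6 | 1-bromo-3-methylbut-2-ene (prenyl bromide) | CC(C)=CCBr | starting material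
7 | [3-bromo-4,6-bis(methoxymethoxy)-2-{[tri(propan-2-yl)silyl]oxymethyl}phenyl]lithium (formed in the flask) | COCOc1cc(OCOC)c(Br)c(CO[Si](C(C)C)(C(C)C)C(C)C)c1[Li] | intermediate
8 | {[2-bromo-3,5-bis(methoxymethoxy)-6-(3-methylbut-2-en-1-yl)phenyl]methoxy}tri(propan-2-yl)silane | COCOc1cc(OCOC)c(Br)c(CO[Si](C(C)C)(C(C)C)C(C)C)c1CC=C(C)C | intermediate
9 | [2,4-bis(methoxymethoxy)-5-(3-methylbut-2-en-1-yl)-6-{[tri(propan-2-yl)silyl]oxymethyl}phenyl]lithium (formed in the flask) | COCOc1cc(OCOC)c([Li])c(CO[Si](C(C)C)(C(C)C)C(C)C)c1CC=C(C)C | intermediate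
10 | 2,4-bis(methoxymethoxy)-5-(3-methylbut-2-en-1-yl)-6-{[tri(propan-2-yl)silyl]oxymethyl}benzaldehyde | COCOc1cc(OCOC)c(C=O)c(CO[Si](C(C)C)(C(C)C)C(C)C)c1CC=C(C)C | intermediate
11 | {[2-(1,3-dioxan-2-yl)-3,5-bis(methoxymethoxy)-6-(3-methylbut-2-en-1-yl)phenyl]methoxy}tri(propan-2-yl)silane | COCOc1cc(OCOC)c(C2OCCCO2)c(CO[Si](C(C)C)(C(C)C)C(C)C)c1CC=C(C)C | intermediate
12 | [2-(1,3-dioxan-2-yl)-3,5-bis(methoxymethoxy)-6-(3-methylbut-2-en-1-yl)phenyl]methanol | COCOc1cc(OCOC)c(C2OCCCO2)c(CO)c1CC=C(C)C | intermediate
13 | 2-(1,3-dioxan-2-yl)-3,5-bis(methoxymethoxy)-6-(3-methylbut-2-en-1-yl)benzaldehyde | COCOc1cc(OCOC)c(C2OCCCO2)c(C=O)c1CC=C(C)C | intermediate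
14 | 2-chloro-1,1-dimethoxyethane (chloroacetaldehyde dimethyl acetal) | COC(CCl)OC | starting material
15 | lithium methoxyethynide (formed in the flask) | [Li]C#COC | intermediate
16 | rac-1-[2-(1,3-dioxan-2-yl)-3,5-bis(methoxymethoxy)-6-(3-methylbut-2-en-1-yl)phenyl]-3-methoxyprop-2-yn-1-ol | COC#CC(O)c1c(C2OCCCO2)c(OCOC)cc(OCOC)c1CC=C(C)C | intermediate
17 | rac-tert-butyl({1-[2-(1,3-dioxan-2-yl)-3,5-bis(methoxymethoxy)-6-(3-methylbut-2-en-1-yl)phenyl]-3-methoxyprop-2-yn-1-yl}oxy)dimethylsilane | COC#CC(O[Si](C)(C)C(C)(C)C)c1c(C2OCCCO2)c(OCOC)cc(OCOC)c1CC=C(C)C | intermediate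
18 | trichloroacetyl chloride | ClC(=O)C(Cl)(Cl)Cl | starting material
19 | propyne | CC#C | starting material
20 | dichloroketene (formed in the flask) | O=C=C(Cl)Cl | intermediate
21 | 4,4-dichloro-3-methylcyclobut-2-en-1-one | CC1=CC(=O)C1(Cl)Cl | intermediate
22 | rac-4-chloro-3-methylcyclobut-2-en-1-one | CC1=CC(=O)C1Cl | intermediate
23 | (E)-4-chloro-3-methylbuta-1,3-dien-1-one (chlorovinylketene, formed in the flask) | O=C=C/C(C)=C/Cl | intermediate
24 | 4-[(E)-1-chloroprop-1-en-2-yl]-3-methoxy-2-{[tert-butyl(dimethyl)silyl]oxy[2-(1,3-dioxan-2-yl)-3,5-bis(methoxymethoxy)-6-(3-methylbut-2-en-1-yl)phenyl]methyl}cyclobut-2-en-1-one (diastereomer mixture, formed in the flask) | COC1=C(C(O[Si](C)(C)C(C)(C)C)c2c(C3OCCCO3)c(OCOC)cc(OCOC)c2CC=C(C)C)C(=O)C1/C(C)=C/Cl | intermediate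
25 | (3E,5E)-6-chloro-3-methoxy-5-methyl-2-{[tert-butyl(dimethyl)silyl]oxy[2-(1,3-dioxan-2-yl)-3,5-bis(methoxymethoxy)-6-(3-methylbut-2-en-1-yl)phenyl]methyl}hexa-1,3,5-trien-1-one (dienylketene, formed in the flask) | O=C=C(C(O[Si](C)(C)C(C)(C)C)c1c(C2OCCCO2)c(OCOC)cc(OCOC)c1CC=C(C)C)/C(OC)=C\C(C)=C\Cl | intermediate
26 | 6-chloro-3-methoxy-5-methyl-2-{[tert-butyl(dimethyl)silyl]oxy[2-(1,3-dioxan-2-yl)-3,5-bis(methoxymethoxy)-6-(3-methylbut-2-en-1-yl)phenyl]methyl}cyclohexa-2,4-dien-1-one (diastereomer mixture, formed in the flask) | COC1=C(C(O[Si](C)(C)C(C)(C)C)c2c(C3OCCCO3)c(OCOC)cc(OCOC)c2CC=C(C)C)C(=O)C(Cl)C(C)=C1 | intermediate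
27 | rac-2-{[tert-butyl(dimethyl)silyl]oxy[2-(1,3-dioxan-2-yl)-3,5-bis(methoxymethoxy)-6-(3-methylbut-2-en-1-yl)phenyl]methyl}-6-chloro-3-methoxy-5-methylphenol | COc1cc(C)c(Cl)c(O)c1C(O[Si](C)(C)C(C)(C)C)c1c(C2OCCCO2)c(OCOC)cc(OCOC)c1CC=C(C)C | intermediate
28 | rac-tert-butyl{[3-chloro-6-methoxy-2-(methoxymethoxy)-4-methylphenyl][2-(1,3-dioxan-2-yl)-3,5-bis(methoxymethoxy)-6-(3-methylbut-2-en-1-yl)phenyl]methoxy}dimethylsilane | COCOc1c(Cl)c(C)cc(OC)c1C(O[Si](C)(C)C(C)(C)C)c1c(C2OCCCO2)c(OCOC)cc(OCOC)c1CC=C(C)C | intermediate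
29 | rac-[3-chloro-6-methoxy-2-(methoxymethoxy)-4-methylphenyl][2-(1,3-dioxan-2-yl)-3,5-bis(methoxymethoxy)-6-(3-methylbut-2-en-1-yl)phenyl]methanol | COCOc1c(Cl)c(C)cc(OC)c1C(O)c1c(C2OCCCO2)c(OCOC)cc(OCOC)c1CC=C(C)C | intermediate
30 | [3-chloro-6-methoxy-2-(methoxymethoxy)-4-methylphenyl][2-(1,3-dioxan-2-yl)-3,5-bis(methoxymethoxy)-6-(3-methylbut-2-en-1-yl)phenyl]methanone | COCOc1c(Cl)c(C)cc(OC)c1C(=O)c1c(C2OCCCO2)c(OCOC)cc(OCOC)c1CC=C(C)C | intermediate
31 | Pestalone F, 2-(3-chloro-2-hydroxy-6-methoxy-4-methylbenzoyl)-4,6-dihydroxy-3-(3-methylbut-2-en-1-yl)benzaldehyde | COc1cc(C)c(Cl)c(O)c1C(=O)c1c(C=O)c(O)cc(O)c1CC=C(C)C | target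

**Step count and risks**

Total step count: 18. Longest linear sequence: 16 steps (steps 1–11, then 14–18); steps 12–13 form the two-step side branch to the cyclobutenone.

Steps most likely to fail:

1. Step 14 (the benzannulation, the proposed new method). The chlorovinylketene may dimerise, be intercepted by the phenol product, or lose HCl faster than the bulky, α-branched alkyne traps it, and the second ring opening/electrocyclisation may stall. The fallback uses known chemistry (directed ortho-metalation and aryllithium addition) and sets out from aldehyde 13. Commercial 3-methoxy-5-methylphenol would be chlorinated ortho to the hydroxyl and para to the methoxy group (SO2Cl2, catalytic secondary amine, toluene) to give 2-chloro-5-methoxy-3-methylphenol F1. MOM protection (MOMCl, i-Pr2NEt) would give 2-chloro-5-methoxy-1-(methoxymethoxy)-3-methylbenzene F2. Deprotonation with n-BuLi/TMEDA in THF at the position flanked by OMOM and OMe would give [3-chloro-6-methoxy-2-(methoxymethoxy)-4-methylphenyl]lithium F3, which would add to 13 at −78 °C to give benzhydrol 29 directly. The route is rejoined at 29 and continues with steps 17 and 18.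

2. Step 13 (mono-dechlorination). Reduction may run on to the chlorine-free cyclobutenone, or allylic transposition on protonation and ZnCl2-promoted chloride migration may place the chlorine on C2, which would give the wrong ring-A isomer. The fallback sets out from 21. Exhaustive reduction (excess Zn, AcOH, TMEDA, EtOH, rt) would give 3-methylcyclobut-2-en-1-one F4. Heating F4 with 17 in toluene, a benzannulation of the established 3-alkylcyclobutenone type, should give the chlorine-free phenol rac-2-{[tert-butyl(dimethyl)silyl]oxy[2-(1,3-dioxan-2-yl)-3,5-bis(methoxymethoxy)-6-(3-methylbut-2-en-1-yl)phenyl]methyl}-3-methoxy-5-methylphenol F5. The chlorine would then be introduced at C4 (ortho to OH, para to OMe) by catalyst-directed ortho-chlorination of the free phenol (NCS, catalytic secondary ammonium salt, toluene, 0 °C), a reagent that is slow toward the isolated prenyl alkene. This gives 27, where the route is rejoined.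

3. Step 18 (global hydrolysis). Under protic acid the C5′ phenol may add to the prenyl double bond (chroman formation) while the dioxane is still being hydrolysed, and the liberated keto aldehyde may not tolerate prolonged acid. The fallback sets out from 30 and unmasks in two non-protic stages. Transacetalisation to acetone with catalytic iodine (acetone, rt → reflux) would free the aldehyde and give 2-[3-chloro-6-methoxy-2-(methoxymethoxy)-4-methylbenzoyl]-4,6-bis(methoxymethoxy)-3-(3-methylbut-2-en-1-yl)benzaldehyde F6. TMSOTf/2,2′-bipyridyl (CH2Cl2, 0 °C) would then exchange the three aryl MOM ethers for trimethylsilyl ethers, giving the tris(trimethylsilyl) ether of Pestalone F F7, which is hydrolysed on aqueous work-up to 31.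

**Further compounds**

F1 | step 14 | 2-chloro-5-methoxy-3-methylphenol | COc1cc(C)c(Cl)c(O)c1
F2 | step 14 | 2-chloro-5-methoxy-1-(methoxymethoxy)-3-methylbenzene | COCOc1cc(OC)cc(C)c1Cl
F3 | step 14 | [3-chloro-6-methoxy-2-(methoxymethoxy)-4-methylphenyl]lithium | COCOc1c([Li])c(OC)cc(C)c1Cl
F4 | step 13 | 3-methylcyclobut-2-en-1-one | CC1=CC(=O)C1
F5 | step 13 | rac-2-{[tert-butyl(dimethyl)silyl]oxy[2-(1,3-dioxan-2-yl)-3,5-bis(methoxymethoxy)-6-(3-methylbut-2-en-1-yl)phenyl]methyl}-3-methoxy-5-methylphenol | COc1cc(C)cc(O)c1C(O[Si](C)(C)C(C)(C)C)c1c(C2OCCCO2)c(OCOC)cc(OCOC)c1CC=C(C)C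
F6 | step 18 | 2-[3-chloro-6-methoxy-2-(methoxymethoxy)-4-methylbenzoyl]-4,6-bis(methoxymethoxy)-3-(3-methylbut-2-en-1-yl)benzaldehyde | COCOc1c(Cl)c(C)cc(OC)c1C(=O)c1c(C=O)c(OCOC)cc(OCOC)c1CC=C(C)C
F7 | step 18 | 2-[3-chloro-6-methoxy-4-methyl-2-(trimethylsilyloxy)benzoyl]-3-(3-methylbut-2-en-1-yl)-4,6-bis(trimethylsilyloxy)benzaldehyde | COc1cc(C)c(Cl)c(O[Si](C)(C)C)c1C(=O)c1c(C=O)c(O[Si](C)(C)C)cc(O[Si](C)(C)C)c1CC=C(C)C
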